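Digriseophene A is cut at the C1–C2 bond of each ring A. The key step exploits the alternating oxygenation of these rings: C2–OH, C4–OMe and C6–OH correspond to the lactone carbonyl, the 4-methoxyl and the ring oxygen of a 4-methoxy-2-pyrone, and the bridge-bearing C3 to pyrone C3, the one nucleophilic carbon of that heterocycle. A CH2-linked bis(4-methoxy-2-pyrone) carrying a benzyl-protected ring-B aroylmethyl group on each C6 is opened by methoxide and reclosed by intramolecular Claisen condensation, which should build both rings A and both benzophenone units in a single operation. Ring B is attached earlier by vinylogous aldol addition to an aldehyde, followed by oxidation.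

Key step: step 7

Remarks on the chemistry:
- The target has no stereocentre. Compound 10 should form as a mixture of meso and racemic diastereomers and is carried on unseparated, because both carbinol centres are oxidised in step 6.
- Intermediates 12–14 are drawn as neutral keto tautomers although they would be present as magnesium enolates.
- Ring B is introduced as an aldehyde, from commercial 2,4-dihydroxy-6-methylbenzaldehyde.
- Steps 1 and 5 are 2:1 couplings that build the symmetric dimer. The second molecule of the doubled component is entered under the atom-adding reagents so that each equation is balanced.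

Step 1
Reactants: 1 triacetic acid lactone (4-hydroxy-6-methyl-2H-pyran-2-one); 2 formaldehyde
Product: 4 3,3'-methylenebis(4-hydroxy-6-methyl-2H-pyran-2-one), via 3-methylidene-6-methylpyran-2,4-dione 3 (not isolated)
Conditions: 1 (2.0 equiv), 37% aq. CH2O (1.0 equiv), EtOH, reflux; product collected by filtration
Reagents that add atoms: triacetic acid lactone (the second molecule of 1 consumed per formaldehyde), Cc1cc(O)cc(=O)o1
Why: Knoevenagel condensation of one molecule of 1 with formaldehyde at C3, the only nucleophilic carbon of the 4-hydroxypyrone, gives the alkylidene dione 3, which is trapped at once by Michael addition of a second molecule of 1 (the dicoumarol-type methylene bridging of cyclic 1,3-dicarbonyl compounds), water being the only by-product.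

Step 2
Reactants: 4 3,3'-methylenebis(4-hydroxy-6-methyl-2H-pyran-2-one)
Product: 5 3,3'-methylenebis(4-methoxy-6-methyl-2H-pyran-2-one)
Conditions: Me2SO4 (3 equiv), K2CO3 (4 equiv), acetone, reflux
Reagents that add atoms: dimethyl sulfate, COS(=O)(=O)OC
Why: Williamson-type O-alkylation of a vinylogous acid, in which the hard electrophile should methylate O4 of each potassium pyronate as in the standard preparation of 4-methoxy-6-methyl-2-pyrone, so that the methyl ether pattern of ring A is in place before that ring is built.

Step 3
Reactants: 6 2,4-dihydroxy-6-methylbenzaldehyde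
Product: 7 4-(benzyloxy)-2-hydroxy-6-methylbenzaldehyde
Conditions: BnBr (1.05 equiv), K2CO3 (1.1 equiv), acetone, rt to 50 °C
Reagents that add atoms: benzyl bromide, BrCc1ccccc1
Why: Williamson ether synthesis selective for the 4-hydroxyl, which is para to the formyl group, more acidic and free, whereas the 2-hydroxyl is held in a hydrogen bond to the aldehyde.

Step 4
Reactants: 7 4-(benzyloxy)-2-hydroxy-6-methylbenzaldehyde
Product: 8 4-(benzyloxy)-2-methoxy-6-methylbenzaldehyde
Conditions: MeI (3 equiv), K2CO3 (2 equiv), DMF, rt to 40 °C
Reagents that add atoms: iodomethane, CI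
Why: Williamson methylation of the remaining chelated phenol, which needs the more forcing MeI/K2CO3 in DMF but has no competing site.

Step 5
Reactants: 5 3,3'-methylenebis(4-methoxy-6-methyl-2H-pyran-2-one); 8 4-(benzyloxy)-2-methoxy-6-methylbenzaldehyde
Product: 10 3,3'-methylenebis{6-[2-(4-benzyloxy-2-methoxy-6-methylphenyl)-2-hydroxyethyl]-4-methoxy-2H-pyran-2-one} (diastereomer mixture), via dilithium bis-dienolate 9 (not isolated)
Conditions: LiN(iPr)2 (LDA, commercial solution, 2.3 equiv), THF, −78 °C; then 8 (2.4 equiv, two molecules incorporated per molecule of 5), −78 °C; AcOH quench at −78 °C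
Reagents that add atoms: 4-(benzyloxy)-2-methoxy-6-methylbenzaldehyde (the second molecule of 8 incorporated per molecule of 5), COc1cc(OCc2ccccc2)cc(C)c1C=O
Why: Twofold vinylogous aldol addition in which the amide base removes a proton from each C6 methyl group (C3 is blocked by the bridge) and each extended dienolate adds through its exocyclic carbon to one molecule of the non-enolisable aldehyde; one equivalent of base per site suffices because the aldolate is not acidic, which avoids the excess base of an ester-level acylation that could metalate the ortho-methyl group of the electrophile, and the two carbinol centres form without control and are removed in step 6.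

Step 6
Reactants: 10 3,3'-methylenebis{6-[2-(4-benzyloxy-2-methoxy-6-methylphenyl)-2-hydroxyethyl]-4-methoxy-2H-pyran-2-one}
Product: 11 3,3'-methylenebis{6-[2-(4-benzyloxy-2-methoxy-6-methylphenyl)-2-oxoethyl]-4-methoxy-2H-pyran-2-one}
Conditions: IBX (3 equiv per hydroxyl), EtOAc, 77 °C; filtration
Reagents that add atoms: none
Why: Oxidation of secondary benzylic β-hydroxy carbonyl compounds to 1,3-dicarbonyl compounds by the pentavalent iodine reagent IBX in hot EtOAc, conditions that should leave the activated methylene, the enol ethers and the benzyl ethers untouched.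

Step 7
Reactants: 11 3,3'-methylenebis{6-[2-(4-benzyloxy-2-methoxy-6-methylphenyl)-2-oxoethyl]-4-methoxy-2H-pyran-2-one}
Product: 15 bis[3-(4-benzyloxy-2-methoxy-6-methylbenzoyl)-2,4-dihydroxy-6-methoxyphenyl]methane (di-O-benzyl digriseophene A), via mono-ring-opened methyl enoate 12 (not isolated), via half-recyclised pyrone-benzophenone 13 (not isolated), via ring-opened half-recyclised methyl enoate 14 (not isolated)
Conditions: Mg(OMe)2 (10 equiv), MeOH, reflux, Ar; then cold 1 M HCl
Reagents that add atoms: none
Why: Mg(OMe)2 first turns each aroylmethyl CH2 into a chelated magnesium enolate; methoxide then adds to the lactone carbonyl (pyrone C2), the ring opens to a methyl β-methoxy enoate in which the ester carbon and C5 stay cis across C3=C4 (CIP descriptor E, because OMe outranks C5), and the central carbon of the freed 1,3-diketone (future C1) attacks the ester carbon (future C2) with loss of methoxide, after which the cyclohexenedione enolises to the phenol and the sequence repeats on the second pyrone (12, 13, 14, then 15). The closest known reaction type is the base-induced Claisen recyclisation of 6-(2-oxoalkyl)-4-oxygenated 2-pyrones to acylphloroglucinols, a pyrone-to-arene ring transformation. Each of the two rings A closes in a 6-(enolexo)-exo-trig mode (the enolate double bond towards the aryl ketone lies outside the new ring and the ester C=O is exo), and no stereocentre is formed. Regiochemistry is fixed by 11 itself, since the carbonyl oxygen of each lactone should emerge as the C2 hydroxyl, the former ring oxygen as the C6 hydroxyl and the pyrone methoxyl as the C4 methyl ether, with the bridge already on C3. The step needs Claisen closure to win over aldol closure and over methanolysis of the 1,3-diketone: the only alternative aldol donor, C3, is a fully substituted enol-ether carbon, the aryl ketone is shielded by its ortho OMe and CH3 groups, magnesium chelation protects the diketone, the cis geometry needed for closure is inherited from the ring, and with methoxide in methanol any addition–elimination at C4 merely returns the methyl ether.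

Step 8
Reactants: 15 bis[3-(4-benzyloxy-2-methoxy-6-methylbenzoyl)-2,4-dihydroxy-6-methoxyphenyl]methane
Product: 16 digriseophene A, bis[2,4-dihydroxy-3-(4-hydroxy-2-methoxy-6-methylbenzoyl)-6-methoxyphenyl]methane
Conditions: H2 (1 atm), 10% Pd/C, EtOAc–MeOH, rt
Reagents that add atoms: none
Why: Catalytic hydrogenolysis of the two aryl benzyl ethers under neutral conditions; the diaryl ketones are flanked by four ortho substituents and chelated by hydroxyls, and the diarylmethane bridge carries no benzylic heteroatom, so both should survive one atmosphere of H2 at room temperature.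

Compound list
1 | triacetic acid lactone (4-hydroxy-6-methyl-2H-pyran-2-one) | Cc1cc(O)cc(=O)o1 | starting material
2 | formaldehyde | C=O | starting material
3 | 3-methylidene-6-methyl-2H-pyran-2,4(3H)-dione | C=C1C(=O)C=C(C)OC1=O | intermediate (not isolated)
4 | 3,3'-methylenebis(4-hydroxy-6-methyl-2H-pyran-2-one) | Cc1cc(O)c(Cc2c(O)cc(C)oc2=O)c(=O)o1 | intermediate
5 | 3,3'-methylenebis(4-methoxy-6-methyl-2H-pyran-2-one) | COc1cc(C)oc(=O)c1Cc1c(OC)cc(C)oc1=O | intermediate
6 | 2,4-dihydroxy-6-methylbenzaldehyde | Cc1cc(O)cc(O)c1C=O | starting material
7 | 4-(benzyloxy)-2-hydroxy-6-methylbenzaldehyde | Cc1cc(OCc2ccccc2)cc(O)c1C=O | intermediate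
8 | 4-(benzyloxy)-2-methoxy-6-methylbenzaldehyde | COc1cc(OCc2ccccc2)cc(C)c1C=O | intermediate
9 | dilithium bis-dienolate of 5 (both C6 methyl groups deprotonated, drawn as lithium 6-methylidene-6H-pyran-2-olates) | C=C1C=C(OC)C(CC2=C(O[Li])OC(=C)C=C2OC)=C(O[Li])O1 | intermediate (not isolated)
10 | 3,3'-methylenebis{6-[2-(4-benzyloxy-2-methoxy-6-methylphenyl)-2-hydroxyethyl]-4-methoxy-2H-pyran-2-one}, mixture of meso and racemic diastereomers, carbinol configurations not defined | COc1cc(CC(O)c2c(C)cc(OCc3ccccc3)cc2OC)oc(=O)c1Cc1c(OC)cc(CC(O)c2c(C)cc(OCc3ccccc3)cc2OC)oc1=O | intermediate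
11 | 3,3'-methylenebis{6-[2-(4-benzyloxy-2-methoxy-6-methylphenyl)-2-oxoethyl]-4-methoxy-2H-pyran-2-one} | COc1cc(CC(=O)c2c(C)cc(OCc3ccccc3)cc2OC)oc(=O)c1Cc1c(OC)cc(CC(=O)c2c(C)cc(OCc3ccccc3)cc2OC)oc1=O | intermediate (precursor of the key step)
12 | methyl (2E)-7-(4-benzyloxy-2-methoxy-6-methylphenyl)-3-methoxy-5,7-dioxo-2-[(pyron-3-yl)methyl]hept-2-enoate, the pyronyl group being the unchanged second half of 11; ester carbon and C4 of the chain cis | COC(=O)/C(Cc1c(OC)cc(CC(=O)c2c(C)cc(OCc3ccccc3)cc2OC)oc1=O)=C(\CC(=O)CC(=O)c1c(C)cc(OCc2ccccc2)cc1OC)OC | intermediate (not isolated)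
13 | half-recyclised compound: one 3-aroyl-2,4-dihydroxy-6-methoxyphenyl ring A joined through CH2 to C3 of the remaining 6-aroylmethyl-4-methoxy-2-pyrone | COc1cc(O)c(C(=O)c2c(C)cc(OCc3ccccc3)cc2OC)c(O)c1Cc1c(OC)cc(CC(=O)c2c(C)cc(OCc3ccccc3)cc2OC)oc1=O | intermediate (not isolated)
14 | methyl (2E)-7-(4-benzyloxy-2-methoxy-6-methylphenyl)-3-methoxy-5,7-dioxo-2-[(ring-A aryl)methyl]hept-2-enoate, the aryl group being the finished ring A of 13 | COC(=O)/C(Cc1c(OC)cc(O)c(C(=O)c2c(C)cc(OCc3ccccc3)cc2OC)c1O)=C(\CC(=O)CC(=O)c1c(C)cc(OCc2ccccc2)cc1OC)OC | intermediate (not isolated)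
15 | bis[3-(4-benzyloxy-2-methoxy-6-methylbenzoyl)-2,4-dihydroxy-6-methoxyphenyl]methane | COc1cc(O)c(C(=O)c2c(C)cc(OCc3ccccc3)cc2OC)c(O)c1Cc1c(OC)cc(O)c(C(=O)c2c(C)cc(OCc3ccccc3)cc2OC)c1O | intermediate (product of the key step)
16 | digriseophene A, bis[2,4-dihydroxy-3-(4-hydroxy-2-methoxy-6-methylbenzoyl)-6-methoxyphenyl]methane | COc1cc(O)c(C(=O)c2c(C)cc(O)cc2OC)c(O)c1Cc1c(OC)cc(O)c(C(=O)c2c(C)cc(O)cc2OC)c1O | target

Total step count: 8
Longest linear sequence: 6 steps (steps 1, 2, 5, 6, 7, 8 from 1; equally steps 3, 4, 5, 6, 7, 8 from 6)

Steps most likely to fail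

Step 7. What may go wrong: opening of the C3-substituted lactone may be slower than methanolysis of the aroylmethyl ketone, or the second recyclisation may stall after the first. Fallback: ring A is taken as a preformed arene and the bridge is made last, all by known reactions. The fallback sets out from 8 and commercial 5-methoxyresorcinol (COc1cc(O)cc(O)c1). Protection with MOMCl and iPr2NEt in CH2Cl2 would give 1-methoxy-3,5-bis(methoxymethoxy)benzene F1. n-BuLi in THF at 0 °C should metalate F1 between the two acetal groups, the stronger pair of directing groups, and addition of the aryllithium to 8 would give racemic (4-benzyloxy-2-methoxy-6-methylphenyl)[4-methoxy-2,6-bis(methoxymethoxy)phenyl]methanol F2. IBX oxidation would give (4-benzyloxy-2-methoxy-6-methylphenyl)[4-methoxy-2,6-bis(methoxymethoxy)phenyl]methanone F3. HCl in MeOH would remove both acetals to give (4-benzyloxy-2-methoxy-6-methylphenyl)(2,6-dihydroxy-4-methoxyphenyl)methanone F4. Condensation of F4, used in excess, with 37% aqueous formaldehyde in dilute NaOH–MeOH should join two molecules of it through one CH2 at the ring position between OH and OMe (the two free positions are equivalent), and the route is rejoined at 15.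

Step 5. What may go wrong: the dilithio species 9 may precipitate or add only once, and the addition to the hindered, electron-rich aldehyde may revert before the quench. Fallback: the side chain is attached before the bridge is built. The fallback sets out from 1 and 8. The dianion of 1 (LiN(iPr)2, 2.2 equiv, THF) should add through its methyl carbon to 8 to give racemic 6-[2-(4-benzyloxy-2-methoxy-6-methylphenyl)-2-hydroxyethyl]-4-hydroxy-2H-pyran-2-one F5. Aqueous formaldehyde (half an equivalent) in EtOH at room temperature, as in step 1, would bridge two molecules of this pyrone at C3, the only nucleophilic carbon while the side chain is at the alcohol level, giving 3,3'-methylenebis{6-[2-(4-benzyloxy-2-methoxy-6-methylphenyl)-2-hydroxyethyl]-4-hydroxy-2H-pyran-2-one} F6 as a diastereomer mixture. O-Methylation as in step 2 (Me2SO4, K2CO3, acetone) leaves the secondary alcohols untouched, and the route is rejoined at 10.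

Step 2. What may go wrong: alkylation of the ambident pyronate at C3 or at the lactone oxygen, giving 3-methyl diones or 2-methoxy-4-pyrones, with two sites that must both react correctly. Fallback: the methyl groups are delivered by Mitsunobu etherification instead of base alkylation. Compound 4 is treated with MeOH, PPh3 and diisopropyl azodicarboxylate in THF, a redox condensation in which the pyrone is the acid partner and which is known to etherify 4-hydroxy-2-pyrones at O4. The fallback sets out from 4, comes back at 5 and makes no new compound.

Further compounds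
F1 | step 7 | 1-methoxy-3,5-bis(methoxymethoxy)benzene | COCOc1cc(OC)cc(OCOC)c1
F2 | step 7 | (4-benzyloxy-2-methoxy-6-methylphenyl)[4-methoxy-2,6-bis(methoxymethoxy)phenyl]methanol, racemic | COCOc1cc(OC)cc(OCOC)c1C(O)c1c(C)cc(OCc2ccccc2)cc1OC
F3 | step 7 | (4-benzyloxy-2-methoxy-6-methylphenyl)[4-methoxy-2,6-bis(methoxymethoxy)phenyl]methanone | COCOc1cc(OC)cc(OCOC)c1C(=O)c1c(C)cc(OCc2ccccc2)cc1OC
F4 | step 7 | (4-benzyloxy-2-methoxy-6-methylphenyl)(2,6-dihydroxy-4-methoxyphenyl)methanone | COc1cc(O)c(C(=O)c2c(C)cc(OCc3ccccc3)cc2OC)c(O)c1
F5 | step 5 | 6-[2-(4-benzyloxy-2-methoxy-6-methylphenyl)-2-hydroxyethyl]-4-hydroxy-2H-pyran-2-one, racemic | O=c1cc(O)cc(CC(O)c2c(C)cc(OCc3ccccc3)cc2OC)o1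
F6 | step 5 | 3,3'-methylenebis{6-[2-(4-benzyloxy-2-methoxy-6-methylphenyl)-2-hydroxyethyl]-4-hydroxy-2H-pyran-2-one}, diastereomer mixture | O=c1oc(CC(O)c2c(C)cc(OCc3ccccc3)cc2OC)cc(O)c1Cc1c(O)cc(CC(O)c2c(C)cc(OCc3ccccc3)cc2OC)oc1=O
F0 | step 2 | none | none
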